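**Plan**
- Retrosynthesis: remove the PMB mask of the lactone enol and the C5 chlorine; cut C6–C7 of the carbocycle (ring B: C4a–C5–C6–C7–C8–C8a); cut C8–C8a between the pyran (ring A) and the lactone-bearing ketone; cut the exocyclic C4a=C5–C6 unit back to a 4-pyranone carbonyl; cut the C1''=C2'' alkene of the dienyl chain.
- Enabling feature: ring B holds the α-ketol C6(=O)–C7(OH)(CH3), the retron of an aldehyde–ketone benzoin union of two carbonyl carbons; once C6–C7 is cut, C8–H is α to the C7 ketone and therefore epimerisable.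
- Forward order: lactone ring C (from ethyl (S)-3-hydroxybutanoate) and pyran ring A (from chlorokojic acid) are made separately; the dienyl chain is joined to ring A by Horner–Wadsworth–Emmons olefination; the pyranone is turned into a pyranylidene acetaldehyde; rings A and C are joined at C8–C8a; ring B is closed last; chlorination and unmasking finish.
- Stereochemistry: C5'' from (S)-2-methylbutan-1-ol; C6' from ethyl (S)-3-hydroxybutanoate; C7 from the chiral triazolylidene catalyst; C8 by dynamic kinetic resolution in the same step; C3' is labile and settles on protonation.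

Key step: step 12

Assumption: C3' of the β-keto-δ-lactone is enolisable and configurationally labile, so it is delivered under thermodynamic control in the last step and the drawn (3'R) keto form is taken as the stable form of the target.

Step 1
Reactants: 1 (S)-2-methylbutan-1-ol; 2 2-(triphenylphosphoranylidene)propanal
Product: 4 (S,E)-2,4-dimethylhex-2-enal, via (S)-2-methylbutanal 3 (not isolated)
Conditions: TEMPO (10 mol%), PhI(OAc)2, CH2Cl2, rt; then 2, toluene, 80 °C
Reagents that add atoms: none
Why: TEMPO/PhI(OAc)2 oxidation stops at the aldehyde, which is used in solution to protect its α-centre, and Wittig olefination with the formyl-stabilised ylide should give the E trisubstituted alkene under thermodynamic control, the C5'' centre coming unchanged from 1.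

Step 2
Reactants: 5 chlorokojic acid [2-(chloromethyl)-5-hydroxy-4H-pyran-4-one]
Product: 6 6-(chloromethyl)-4-oxo-4H-pyran-3-yl trifluoromethanesulfonate
Conditions: Tf2O, 2,6-lutidine, CH2Cl2, −78 → 0 °C
Reagents that add atoms: trifluoromethanesulfonic anhydride, O=S(=O)(C(F)(F)F)OS(=O)(=O)C(F)(F)F
Why: O-sulfonylation of the acidic enolic 5-OH (enol triflate formation), the hindered base avoiding quaternisation at the chloromethyl group.

Step 3
Reactants: 6 6-(chloromethyl)-4-oxo-4H-pyran-3-yl trifluoromethanesulfonate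
Product: 7 diethyl {[4-oxo-5-(trifluoromethanesulfonyloxy)-4H-pyran-2-yl]methyl}phosphonate
Conditions: P(OEt)3, toluene, 110 °C
Reagents that add atoms: triethyl phosphite, CCOP(OCC)OCC
Why: Michaelis–Arbuzov reaction at the activated primary chloride (a vinylogous α-halo ketone), the enol triflate being inert to the phosphite without a metal catalyst.

Step 4
Reactants: 7 diethyl {[4-oxo-5-(trifluoromethanesulfonyloxy)-4H-pyran-2-yl]methyl}phosphonate; 4 (S,E)-2,4-dimethylhex-2-enal
Product: 8 6-[(1E,3E,5S)-3,5-dimethylhepta-1,3-dien-1-yl]-4-oxo-4H-pyran-3-yl trifluoromethanesulfonate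
Conditions: LiN(SiMe3)2, THF, −78 → 0 °C
Reagents that add atoms: none
Why: Horner–Wadsworth–Emmons olefination of the pyranone-stabilised phosphonate carbanion with the enal should give the new C1''=C2'' alkene E under thermodynamic control, leaving the existing E alkene and C5'' untouched.

Step 5
Reactants: 8 6-[(1E,3E,5S)-3,5-dimethylhepta-1,3-dien-1-yl]-4-oxo-4H-pyran-3-yl trifluoromethanesulfonate; 9 ethynylmagnesium bromide
Product: 11 6-[(1E,3E,5S)-3,5-dimethylhepta-1,3-dien-1-yl]-4-(2-oxoethylidene)-4H-pyran-3-yl trifluoromethanesulfonate, via propargylic alcohol 10 (not isolated)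
Conditions: HC≡CMgBr, THF, −40 → 0 °C; then 10% aq. H2SO4, THF, 0 °C → rt
Reagents that add atoms: water, O (the aldehyde oxygen; the original C4 oxygen leaves as water)
Why: 1,2-addition of the acetylide to the pyranone carbonyl, then acid ionisation to the 4-ethynylpyrylium ion and hydration at the alkyne terminus (Meyer–Schuster rearrangement), should end at the push–pull pyranylidene acetaldehyde as thermodynamic sink; the exocyclic alkene geometry is labile and needs no control.

Step 6
Reactants: 12 ethyl (S)-3-hydroxybutanoate; 13 tert-butyl acetate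
Product: 14 tert-butyl (S)-5-hydroxy-3-oxohexanoate
Conditions: LiN(i-Pr)2 (3.3 equiv), 13 (3.3 equiv), THF, −78 → −30 °C
Reagents that add atoms: none
Why: crossed Claisen condensation of the ester with excess lithium enolate of tert-butyl acetate, the alkoxide formed in the flask shielding the carbinol centre, which is not touched.

Step 7
Reactants: 14 tert-butyl (S)-5-hydroxy-3-oxohexanoate
Product: 15 (S)-6-methyloxane-2,4-dione
Conditions: TFA, CH2Cl2, rt
Reagents that add atoms: none
Why: acidolysis of the tert-butyl ester and spontaneous δ-lactonisation of the 5-hydroxy-3-oxo acid, with retention at the carbinol carbon because the C–O bond is not broken.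

Step 8
Reactants: 15 (S)-6-methyloxane-2,4-dione; 16 chloroacetone
Product: 17 (S)-4-hydroxy-6-methyl-3-(2-oxopropyl)-5,6-dihydro-2H-pyran-2-one (enol form of the 3-acetonyl dione)
Conditions: KOH (1.0 equiv), H2O, NaI (cat.), 0 °C → rt; careful acidification to pH 3
Reagents that add atoms: none
Why: enolate C-alkylation of the cyclic β-keto lactone with an α-chloro ketone, the protic medium and soft electrophile favouring C- over O-alkylation.

Step 9
Reactants: 17 (S)-4-hydroxy-6-methyl-3-(2-oxopropyl)-5,6-dihydro-2H-pyran-2-one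
Product: 18 (S)-4-[(4-methoxybenzyl)oxy]-6-methyl-3-(2-oxopropyl)-5,6-dihydro-2H-pyran-2-one
Conditions: 4-methoxybenzyl alcohol, PPh3, DIAD, THF, 0 °C → rt
Reagents that add atoms: 4-methoxybenzyl alcohol, COc1ccc(CO)cc1
Why: Mitsunobu O-alkylation of the vinylogous acid at the 4-oxygen under neutral conditions, which avoids C-alkylation and the acid-induced furan closure of the 1,4-dicarbonyl unit.

Step 10
Reactants: 18 (S)-4-[(4-methoxybenzyl)oxy]-6-methyl-3-(2-oxopropyl)-5,6-dihydro-2H-pyran-2-one
Product: 19 (S)-4-[(4-methoxybenzyl)oxy]-6-methyl-3-[2-(trimethylsilyloxy)prop-1-en-1-yl]-5,6-dihydro-2H-pyran-2-one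
Conditions: TMSCl, Et3N, DMF, 50 °C
Reagents that add atoms: chlorotrimethylsilane, C[Si](C)(C)Cl
Why: silyl enol ether formation under equilibrating conditions should give the more substituted regioisomer, whose enol double bond is conjugated with the lactone alkene.

Step 11
Reactants: 11 6-[(1E,3E,5S)-3,5-dimethylhepta-1,3-dien-1-yl]-4-(2-oxoethylidene)-4H-pyran-3-yl trifluoromethanesulfonate; 19 (S)-4-[(4-methoxybenzyl)oxy]-6-methyl-3-[2-(trimethylsilyloxy)prop-1-en-1-yl]-5,6-dihydro-2H-pyran-2-one
Product: 20 (6S)-3-{1-[6-((1E,3E,5S)-3,5-dimethylhepta-1,3-dien-1-yl)-4-(2-oxoethylidene)-4H-pyran-3-yl]-2-oxopropyl}-4-[(4-methoxybenzyl)oxy]-6-methyl-5,6-dihydro-2H-pyran-2-one (both epimers at the new CH carbon C8)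
Conditions: Pd2(dba)3 (2.5 mol%), P(t-Bu)3 (10 mol%), ZnF2 (0.7 equiv), CsF (0.3 equiv), DMF, 60 °C
Reagents that add atoms: none
Why: Pd-catalysed α-alkenylation of a ketone enolate (oxidative addition of the enol triflate to zerovalent palladium, fluoride-triggered transmetalation of the zinc enolate from 19, reductive elimination at a carbon without β-hydrogen) forms C8–C8a; C8 arises as an epimer mixture, which is intended.

Step 12
Reactants: 20 (6S)-3-{1-[6-((1E,3E,5S)-3,5-dimethylhepta-1,3-dien-1-yl)-4-(2-oxoethylidene)-4H-pyran-3-yl]-2-oxopropyl}-4-[(4-methoxybenzyl)oxy]-6-methyl-5,6-dihydro-2H-pyran-2-one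
Product: 21 (7S,8R)-3-[(1E,3E,5S)-3,5-dimethylhepta-1,3-dien-1-yl]-7-hydroxy-8-{(6S)-4-[(4-methoxybenzyl)oxy]-6-methyl-2-oxo-5,6-dihydro-2H-pyran-3-yl}-7-methyl-7,8-dihydro-6H-isochromen-6-one (7-OH and the C8 lactone substituent cis)
Conditions: cis-1-amino-2-indanol-derived N-pentafluorophenyl bicyclic triazolium tetrafluoroborate (20 mol%, enantiomer selected for the 7S carbinol), DBU (30 mol%), 4 Å MS, toluene, 25 °C
Reagents that add atoms: none
Why: Proposed new method: the chiral triazolylidene adds to the aldehyde carbon C6 of 20, the resulting Breslow intermediate attacks the C7 methyl ketone as an acyl anion (6-exo-trig closure of ring B through the new C6–C7 bond), and proton transfer with loss of the carbene gives the α-ketol, so two carbonyl carbons of like polarity are joined by polarity reversal. The closest known reaction types are the enantioselective intramolecular crossed aldehyde–ketone benzoin cyclisation of aryl aldehydes carrying a tethered methyl ketone and the dynamic kinetic cross-benzoin of enolisable α-stereogenic ketones; neither has been shown with a pyranylidene acetaldehyde (a vinylogous formate) as donor or with both features combined. C7 is set by the catalyst, whose indane wall selects the ketone face in the hydrogen-bonded transition state in which the ketone oxygen points to the enol OH and the methyl group is pseudo-axial. C8 is set by dynamic kinetic resolution: in 20 its proton is α to the C7 ketone and doubly allylic, so DBU interconverts the two epimers, and the epimer that places the lactone pseudo-axial (no allylic strain with C1–H) and anti to the C7 methyl should close faster to the 7-OH/8-lactone cis product; in 21 C8 is no longer α to a carbonyl, so the result is locked. The step needs acyl-anion instead of homoenolate reactivity, secured because the β-carbon C4a is fully substituted and could only close a four-membered ring, and it needs the aldehyde on the C8a side of C4a=C5, secured by the easy rotation about this push–pull alkene. C5 carries no chlorine yet because an α-chloro enal would expel chloride from the Breslow intermediate.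

Step 13
Reactants: 21 (7S,8R)-3-[(1E,3E,5S)-3,5-dimethylhepta-1,3-dien-1-yl]-7-hydroxy-8-{(6S)-4-[(4-methoxybenzyl)oxy]-6-methyl-2-oxo-5,6-dihydro-2H-pyran-3-yl}-7-methyl-7,8-dihydro-6H-isochromen-6-one
Product: 22 (7S,8R)-5-chloro-3-[(1E,3E,5S)-3,5-dimethylhepta-1,3-dien-1-yl]-7-hydroxy-8-{(6S)-4-[(4-methoxybenzyl)oxy]-6-methyl-2-oxo-5,6-dihydro-2H-pyran-3-yl}-7-methyl-7,8-dihydro-6H-isochromen-6-one
Conditions: NCS (1.05 equiv), MeCN, 0 °C → rt, dark
Reagents that add atoms: N-chlorosuccinimide, O=C1CCC(=O)N1Cl
Why: electrophilic chlorination at C5, the α-carbon of the cross-conjugated vinylogous 4-pyranone and terminus of both dienol ether paths from the ring oxygen, while the lactone C3' is blocked as a fully substituted enol ether.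

Step 14
Reactants: 22 (7S,8R)-5-chloro-3-[(1E,3E,5S)-3,5-dimethylhepta-1,3-dien-1-yl]-7-hydroxy-8-{(6S)-4-[(4-methoxybenzyl)oxy]-6-methyl-2-oxo-5,6-dihydro-2H-pyran-3-yl}-7-methyl-7,8-dihydro-6H-isochromen-6-one
Product: 23 (7S,8S)-5-chloro-3-[(1E,3E,5S)-3,5-dimethylhepta-1,3-dien-1-yl]-7-hydroxy-7-methyl-8-[(3R,6S)-6-methyl-2,4-dioxooxan-3-yl]-7,8-dihydro-6H-isochromen-6-one (target)
Conditions: TFA (10 vol%), anisole (5 equiv), CH2Cl2, 0 °C
Reagents that add atoms: none
Why: acidolysis of the 4-methoxybenzyl vinylogous ester (SN1 loss of the benzylic cation, trapped by anisole in a Friedel–Crafts alkylation) frees the enol, which protonates at C3' under thermodynamic control; the acid-tolerant chloro-isochromenone core, the diene, C7 and C8 are not touched and the base- and amine-sensitive pyran is never exposed to nucleophiles.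

**Compound list**
1 | (S)-2-methylbutan-1-ol | CC[C@H](C)CO | starting material
2 | 2-(triphenylphosphoranylidene)propanal | CC(C=O)=P(c1ccccc1)(c1ccccc1)c1ccccc1 | starting material
3 | (S)-2-methylbutanal | CC[C@H](C)C=O | intermediate
4 | (S,E)-2,4-dimethylhex-2-enal | CC[C@H](C)/C=C(C)/C=O | intermediate
5 | chlorokojic acid, 2-(chloromethyl)-5-hydroxy-4H-pyran-4-one | O=C1C=C(CCl)OC=C1O | starting material
6 | 6-(chloromethyl)-4-oxo-4H-pyran-3-yl trifluoromethanesulfonate | O=C1C=C(CCl)OC=C1OS(=O)(=O)C(F)(F)F | intermediate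
7 | diethyl {[4-oxo-5-(trifluoromethanesulfonyloxy)-4H-pyran-2-yl]methyl}phosphonate | CCOP(=O)(CC1=CC(=O)C(OS(=O)(=O)C(F)(F)F)=CO1)OCC | intermediate
8 | 6-[(1E,3E,5S)-3,5-dimethylhepta-1,3-dien-1-yl]-4-oxo-4H-pyran-3-yl trifluoromethanesulfonate | CC[C@H](C)/C=C(C)/C=C/C1=CC(=O)C(OS(=O)(=O)C(F)(F)F)=CO1 | intermediate
9 | ethynylmagnesium bromide | C#C[Mg]Br | starting material
10 | 6-[(1E,3E,5S)-3,5-dimethylhepta-1,3-dien-1-yl]-4-ethynyl-4-hydroxy-4H-pyran-3-yl trifluoromethanesulfonate (both C4 epimers) | CC[C@H](C)/C=C(C)/C=C/C1=CC(O)(C#C)C(OS(=O)(=O)C(F)(F)F)=CO1 | intermediate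
11 | 6-[(1E,3E,5S)-3,5-dimethylhepta-1,3-dien-1-yl]-4-(2-oxoethylidene)-4H-pyran-3-yl trifluoromethanesulfonate (exocyclic alkene isomers interconvert) | CC[C@H](C)/C=C(C)/C=C/C1=CC(=CC=O)C(OS(=O)(=O)C(F)(F)F)=CO1 | intermediate
12 | ethyl (S)-3-hydroxybutanoate | CCOC(=O)C[C@H](C)O | starting material
13 | tert-butyl acetate | CC(=O)OC(C)(C)C | starting material
14 | tert-butyl (S)-5-hydroxy-3-oxohexanoate | C[C@H](O)CC(=O)CC(=O)OC(C)(C)C | intermediate
15 | (S)-6-methyloxane-2,4-dione | C[C@H]1CC(=O)CC(=O)O1 | intermediate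
16 | chloroacetone | CC(=O)CCl | starting material
17 | (S)-4-hydroxy-6-methyl-3-(2-oxopropyl)-5,6-dihydro-2H-pyran-2-one | CC(=O)CC1=C(O)C[C@H](C)OC1=O | intermediate
18 | (S)-4-[(4-methoxybenzyl)oxy]-6-methyl-3-(2-oxopropyl)-5,6-dihydro-2H-pyran-2-one | CC(=O)CC1=C(OCc2ccc(OC)cc2)C[C@H](C)OC1=O | intermediate
19 | (S)-4-[(4-methoxybenzyl)oxy]-6-methyl-3-[2-(trimethylsilyloxy)prop-1-en-1-yl]-5,6-dihydro-2H-pyran-2-one | CC(O[Si](C)(C)C)=CC1=C(OCc2ccc(OC)cc2)C[C@H](C)OC1=O | intermediate
20 | (6S)-3-{1-[6-((1E,3E,5S)-3,5-dimethylhepta-1,3-dien-1-yl)-4-(2-oxoethylidene)-4H-pyran-3-yl]-2-oxopropyl}-4-[(4-methoxybenzyl)oxy]-6-methyl-5,6-dihydro-2H-pyran-2-one (C8 epimers) | CC[C@H](C)/C=C(C)/C=C/C1=CC(=CC=O)C(=CO1)C(C(C)=O)C2=C(OCc3ccc(OC)cc3)C[C@H](C)OC2=O | intermediate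
21 | (7S,8R)-3-[(1E,3E,5S)-3,5-dimethylhepta-1,3-dien-1-yl]-7-hydroxy-8-{(6S)-4-[(4-methoxybenzyl)oxy]-6-methyl-2-oxo-5,6-dihydro-2H-pyran-3-yl}-7-methyl-7,8-dihydro-6H-isochromen-6-one | CC[C@H](C)/C=C(C)/C=C/C1=CC2=CC(=O)[C@@](C)(O)[C@@H](C3=C(OCc4ccc(OC)cc4)C[C@H](C)OC3=O)C2=CO1 | intermediate
22 | (7S,8R)-5-chloro-3-[(1E,3E,5S)-3,5-dimethylhepta-1,3-dien-1-yl]-7-hydroxy-8-{(6S)-4-[(4-methoxybenzyl)oxy]-6-methyl-2-oxo-5,6-dihydro-2H-pyran-3-yl}-7-methyl-7,8-dihydro-6H-isochromen-6-one | CC[C@H](C)/C=C(C)/C=C/C1=CC2=C(Cl)C(=O)[C@@](C)(O)[C@@H](C3=C(OCc4ccc(OC)cc4)C[C@H](C)OC3=O)C2=CO1 | intermediate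
23 | (7S,8S)-5-chloro-3-[(1E,3E,5S)-3,5-dimethylhepta-1,3-dien-1-yl]-7-hydroxy-7-methyl-8-[(3R,6S)-6-methyl-2,4-dioxooxan-3-yl]-7,8-dihydro-6H-isochromen-6-one | CC[C@H](C)/C=C(C)/C=C/C1=CC2=C(Cl)C(=O)[C@@](C)(O)[C@@H]([C@@H]3C(=O)C[C@H](C)OC3=O)C2=CO1 | target

**Totals**
Total step count: 14. Longest linear sequence: 9 steps (steps 6–14, from ethyl (S)-3-hydroxybutanoate).

**Steps most likely to fail**

1. Step 12 (Proposed new method). The carbene may add too slowly to the deactivated push–pull aldehyde, or the Breslow intermediate may react through its vinylogous positions. Ring closure may also outrun epimerisation at C8, so that the resolution is not dynamic. Competing aldol closure of the C8 enolate onto the aldehyde is a further risk. The fallback uses known chemistry and sets out from 20. SmI2 (2.2 equiv) with t-BuOH in THF at −78 °C should effect the intramolecular aldehyde–ketone pinacol coupling of the same two carbonyl carbons to the cis-6,7-diol F1. MnO2 in CH2Cl2 should then oxidise only the secondary allylic C6 carbinol to the ketol. Because the (6S) lactone centre makes all C7/C8 isomers diastereomers, the (7S,8R) isomer is separated by chromatography and the route is rejoined at 21.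

2. Step 11. Oxidative addition of the electron-rich enol triflate may be sluggish, the zinc enolate may add to the aldehyde in an aldol reaction, or it may be protonated before transmetalation. The fallback sets out from 8. The same silyl dienol ether 19 is coupled with the electron-poor pyranone triflate 8 (Pd2(dba)3, P(t-Bu)3, ZnF2, CsF, DMF), with no aldehyde in the flask, to give the pyranone ketone F2. The ketone is then masked in the flask as its lithium enolate (LiN(SiMe3)2, THF, −78 °C) and HC≡CMgBr/CeCl3 is added to the pyranone carbonyl. Work-up with aq. H2SO4 brings about the Meyer–Schuster shift and reprotonates the enolate, rejoining the route at 20.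

3. Step 5. The Grignard reagent may add in conjugate fashion at the unsubstituted C6–H position, or water may attack the ethynylpyrylium ion at the ring α-carbon and open the ring instead of hydrating the alkyne terminus. The fallback sets out from 8. MeMgBr/CeCl3 in THF at −78 °C followed by HBF4·OEt2 should give the 4-methylpyrylium tetrafluoroborate F3. Condensation of its acidic methyl group with N,N-dimethylformamide dimethyl acetal gives the 4-(2-dimethylaminovinyl)pyrylium tetrafluoroborate F4. Hydrolysis with aqueous NaHCO3 releases the aldehyde and rejoins the route at 11.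

**Further compounds**
F1 | step 12 | 3-[(1E,3E,5S)-3,5-dimethylhepta-1,3-dien-1-yl]-8-{(6S)-4-[(4-methoxybenzyl)oxy]-6-methyl-2-oxo-5,6-dihydro-2H-pyran-3-yl}-7-methyl-7,8-dihydro-6H-isochromene-6,7-diol (cis-diol, C7/C8 isomers) | CC[C@H](C)/C=C(C)/C=C/C1=CC2=CC(O)C(C)(O)C(C3=C(OCc4ccc(OC)cc4)C[C@H](C)OC3=O)C2=CO1
F2 | step 11 | (6S)-3-{1-[6-((1E,3E,5S)-3,5-dimethylhepta-1,3-dien-1-yl)-4-oxo-4H-pyran-3-yl]-2-oxopropyl}-4-[(4-methoxybenzyl)oxy]-6-methyl-5,6-dihydro-2H-pyran-2-one | CC[C@H](C)/C=C(C)/C=C/C1=CC(=O)C(=CO1)C(C(C)=O)C2=C(OCc3ccc(OC)cc3)C[C@H](C)OC2=O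
F3 | step 5 | 2-[(1E,3E,5S)-3,5-dimethylhepta-1,3-dien-1-yl]-4-methyl-5-(trifluoromethanesulfonyloxy)pyrylium tetrafluoroborate | CC[C@H](C)/C=C(C)/C=C/c1cc(C)c(OS(=O)(=O)C(F)(F)F)c[o+]1.F[B-](F)(F)F
F4 | step 5 | 4-[(E)-2-(dimethylamino)vinyl]-2-[(1E,3E,5S)-3,5-dimethylhepta-1,3-dien-1-yl]-5-(trifluoromethanesulfonyloxy)pyrylium tetrafluoroborate | CC[C@H](C)/C=C(C)/C=C/c1cc(/C=C/N(C)C)c(OS(=O)(=O)C(F)(F)F)c[o+]1.F[B-](F)(F)F
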